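**Plan**

1. Ring A is numbered C1 (aroyl), C2 and C6 (OH), C3 and C5 (prenyl), C4 (OMe). The retrosynthesis cuts C1–C2 and C5–C6 and puts a CH2–CH2 bridge back between C2 and C5, so ring A becomes the product of a Diels–Alder addition followed by loss of ethylene.
2. Enabling feature: C2–C3–C4–C5 carry O, prenyl, O, prenyl, the pattern of a 2,6-dialkylated 3-oxycyclohex-2-enone. C1–C6 carry aroyl and O, the pattern of a 3-alkoxy ynone.
3. Forward order: ring B is bought as methyl 4-hydroxybenzoate and extended to the ynone. Cyclohexane-1,3-dione takes up both prenyl groups by enolate alkylation and is converted into a 1,3-bis(silyloxy)diene, and this carbocycle becomes ring A in the key step.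
4. The three ring A oxygens arrive differentiated (C2 OSi(iPr)3, C4 OSiMe3, C6 OMe). C4 is unmasked and methylated alone, and the single ortho methyl ether is cleaved by chelation to the ketone while the other ortho oxygen is still silylated. A phenolate already chelated to the ketone would hold the carbonyl oxygen away from a second ortho ether, and the prenyl groups rule out forcing Lewis acids.
5. Stereochemistry: the target is achiral. The stereocentres of the alkylated enone and of the bicyclic adduct are racemic and disappear along the way.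

Key step: step 8

Remark: prenyl stands for 3-methylbut-2-enyl, and 2-substituted cyclohexane-1,3-diones are written as diketo tautomers although they are largely enolised.

**Step 1**
Reactants: 1 cyclohexane-1,3-dione; 2 prenyl bromide (1-bromo-3-methylbut-2-ene)
Product: 3 2-(3-methylbut-2-enyl)cyclohexane-1,3-dione
Conditions: KOH, H2O, 0 °C → rt
Reagents that add atoms: none
Why: C-alkylation of a cyclic 1,3-dione enolate, in which water hydrogen-bonds the enolate oxygens so that the soft allylic bromide should be taken up at C2, the carbon between the two carbonyl groups.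

**Step 2**
Reactants: 3 2-(3-methylbut-2-enyl)cyclohexane-1,3-dione
Product: 4 2-(3-methylbut-2-enyl)-3-(triisopropylsilyloxy)cyclohex-2-en-1-one
Conditions: iPr3SiOTf, Et3N, CH2Cl2, 0 °C
Reagents that add atoms: triisopropylsilyl trifluoromethanesulfonate, CC(C)[Si](OS(=O)(=O)C(F)(F)F)(C(C)C)C(C)C
Why: O-silylation of the enolised dione with a hard silyl triflate should give the vinylogous silyl ester as a single regioisomer because 3 is symmetric, and the basic medium avoids the acid-catalysed addition of the enol to the prenyl double bond.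

**Step 3**
Reactants: 4 2-(3-methylbut-2-enyl)-3-(triisopropylsilyloxy)cyclohex-2-en-1-one; 2 prenyl bromide
Product: 6 2,6-bis(3-methylbut-2-enyl)-3-(triisopropylsilyloxy)cyclohex-2-en-1-one (racemic), via lithium dienolate 5 (not isolated)
Conditions: LiN(iPr)2, THF, −78 °C; then 2, −78 → −20 °C
Reagents that add atoms: none
Why: Stork–Danheiser-type kinetic α′-deprotonation gives the cross-conjugated dienolate 5, whose only nucleophilic carbon is C6, and SN2 alkylation by the allylic bromide places the second prenyl group there; the bulky silyl group resists transfer to the enolate oxygen, and the new stereocentre is racemic and is erased in step 4.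

**Step 4**
Reactants: 6 2,6-bis(3-methylbut-2-enyl)-3-(triisopropylsilyloxy)cyclohex-2-en-1-one
Product: 8 2,4-bis(3-methylbut-2-enyl)-1-(triisopropylsilyloxy)-3-(trimethylsilyloxy)cyclohexa-1,3-diene, via lithium dienolate 7 (not isolated)
Conditions: LiN(iPr)2, THF, −78 °C; Me3SiCl, −78 → 0 °C; pentane, filtration, no aqueous work-up
Reagents that add atoms: chlorotrimethylsilane, C[Si](C)(C)Cl
Why: Kinetic deprotonation of the vinylogous ester again takes the α′ proton at C6 rather than a γ proton at C4, and silyl enol ether formation on oxygen of the hindered dienolate 7 fixes a 1,3-dioxygenated cyclohexa-1,3-diene with both prenyl groups on diene carbons.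

**Step 5**
Reactants: 9 methyl 4-hydroxybenzoate
Product: 10 methyl 4-(triisopropylsilyloxy)benzoate
Conditions: iPr3SiCl, imidazole, DMF, rt
Reagents that add atoms: chlorotriisopropylsilane, CC(C)[Si](Cl)(C(C)C)C(C)C
Why: Imidazole-promoted phenol silylation installs on ring B an ether that tolerates base and heat and falls to fluoride.

**Step 6**
Reactants: 10 methyl 4-(triisopropylsilyloxy)benzoate
Product: 11 N-methoxy-N-methyl-4-(triisopropylsilyloxy)benzamide
Conditions: MeNH(OMe)·HCl, iPrMgCl, THF, −20 → 0 °C
Reagents that add atoms: N,O-dimethylhydroxylamine hydrochloride, CNOC.Cl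
Why: Weinreb amide formation from an ester with the chloromagnesium amide of N,O-dimethylhydroxylamine is a plain acyl substitution that leaves the aryl silyl ether untouched.

**Step 7**
Reactants: 12 chloroacetaldehyde dimethyl acetal (2-chloro-1,1-dimethoxyethane); 11 N-methoxy-N-methyl-4-(triisopropylsilyloxy)benzamide
Product: 14 3-methoxy-1-[4-(triisopropylsilyloxy)phenyl]prop-2-yn-1-one, via lithium methoxyacetylide 13 (not isolated)
Conditions: Et2NH, nBuLi (3 equiv per 12), THF, 0 °C; 12, 0 °C; then 11, −78 → −30 °C; inverse quench into cold aq. NaH2PO4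
Reagents that add atoms: none
Why: Three equivalents of LiNEt2 remove methanol and HCl from 12 and metalate the alkyne (the usual in situ route to lithium alkoxyacetylides), and Weinreb ketone synthesis stops at the ynone because the chelated tetrahedral adduct lasts until the cold, mildly acidic quench, which also protonates the amines before they can add to 14.

**Step 8**
Reactants: 8 2,4-bis(3-methylbut-2-enyl)-1-(triisopropylsilyloxy)-3-(trimethylsilyloxy)cyclohexa-1,3-diene; 14 3-methoxy-1-[4-(triisopropylsilyloxy)phenyl]prop-2-yn-1-one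
Product: 16 [2-methoxy-3,5-bis(3-methylbut-2-enyl)-6-(triisopropylsilyloxy)-4-(trimethylsilyloxy)phenyl][4-(triisopropylsilyloxy)phenyl]methanone, via bicyclo[2.2.2]octadiene adduct 15 (not isolated)
Conditions: mesitylene (2 M), BHT (cat.), base-washed sealed tube, Ar, 130 °C, then 175 °C
Reagents that add atoms: none
Why: Proposed new method: both oxygen donors of diene 8 raise the orbital coefficient at its prenyl-bearing terminus, which should bond to the methoxy-bearing β-carbon of ynone 14 (C5–C6) slightly ahead of the bond between the silyloxy-bearing terminus and the aroyl-bearing α-carbon (C1–C2), an asynchronous normal-demand [4+2] cycloaddition leading to adduct 15. At the higher temperature 15 should expel its CH2–CH2 bridge as ethylene by retro-[4+2] reaction, so ring A is closed by an intermolecular two-bond cycloaddition and made aromatic irreversibly by cycloreversion. The closest known reaction is the Alder–Rickert phenol synthesis from 1-alkoxy-3-silyloxy- or 1,3-bis(silyloxy)cyclohexa-1,3-dienes and acetylenic esters or ketones; not yet shown are an alkyne partner that carries a donor oxygen opposite the carbonyl group and a diene substituted on all four carbons. Three design features should help: the methyl ynol ether has no β-hydrogen and cannot fragment to a ketene by retro-ene reaction on heating, the linear alkyne is sterically slim (1,4-disubstituted cyclohexadienes are known to add acetylenic dienophiles), and the bridgehead silyloxy group points away from the forming bonds. The only selectivity required is regiochemical, and it rests on matched polarisation, since the nucleophilic diene terminus meets the carbon β to the ketone, which remains the acceptor site of the donor–acceptor alkyne. The two bridgehead stereocentres of 15 form as a racemate and vanish on aromatisation, so no stereocontrol is needed.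

**Step 9**
Reactants: 16 [2-methoxy-3,5-bis(3-methylbut-2-enyl)-6-(triisopropylsilyloxy)-4-(trimethylsilyloxy)phenyl][4-(triisopropylsilyloxy)phenyl]methanone
Product: 17 [4-hydroxy-2-methoxy-3,5-bis(3-methylbut-2-enyl)-6-(triisopropylsilyloxy)phenyl][4-(triisopropylsilyloxy)phenyl]methanone
Conditions: MeOH, citric acid (cat.), 0 °C → rt
Reagents that add atoms: none
Why: Solvolytic desilylation of an aryl trimethylsilyl ether is far faster than that of aryl triisopropylsilyl ethers, so only the C4 oxygen should be freed.

**Step 10**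
Reactants: 17 [4-hydroxy-2-methoxy-3,5-bis(3-methylbut-2-enyl)-6-(triisopropylsilyloxy)phenyl][4-(triisopropylsilyloxy)phenyl]methanone
Product: 18 [2,4-dimethoxy-3,5-bis(3-methylbut-2-enyl)-6-(triisopropylsilyloxy)phenyl][4-(triisopropylsilyloxy)phenyl]methanone
Conditions: MeI, K2CO3, acetone, 45 °C
Reagents that add atoms: iodomethane, CI
Why: Williamson O-methylation of the only free phenol, in which the flanking prenyl groups slow but do not block attack on the small electrophile and K2CO3 in dry acetone leaves both silyl ethers in place.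

**Step 11**
Reactants: 18 [2,4-dimethoxy-3,5-bis(3-methylbut-2-enyl)-6-(triisopropylsilyloxy)phenyl][4-(triisopropylsilyloxy)phenyl]methanone
Product: 19 [2-hydroxy-4-methoxy-3,5-bis(3-methylbut-2-enyl)-6-(triisopropylsilyloxy)phenyl][4-(triisopropylsilyloxy)phenyl]methanone
Conditions: MgI2·OEt2, THF, 60 °C; then aq. NH4Cl/Na2S2O3
Reagents that add atoms: none
Why: Chelation-directed aryl methyl ether cleavage, in which MgI2 binds the ketone oxygen and the neighbouring methoxy oxygen in a six-membered chelate and iodide removes the methyl group by SN2, while the C4 ether cannot chelate and the hindered, weakly basic silyl ether oxygen does not compete; this mild reagent is known to cleave methyl ethers ortho to a carbonyl group in C-prenylated flavanones without closing the prenyl group onto the phenol, as boron and aluminium halides tend to do.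

**Step 12**
Reactants: 19 [2-hydroxy-4-methoxy-3,5-bis(3-methylbut-2-enyl)-6-(triisopropylsilyloxy)phenyl][4-(triisopropylsilyloxy)phenyl]methanone
Product: 20 vismiaphenone D, [2,6-dihydroxy-4-methoxy-3,5-bis(3-methylbut-2-enyl)phenyl](4-hydroxyphenyl)methanone
Conditions: Bu4NF, AcOH, THF, 0 °C → rt
Reagents that add atoms: none
Why: Fluoride-induced desilylation removes both aryl silyl ethers at once, and the acetic acid buffer keeps the o-prenylphenols away from strong acid and strong base.

**Compound list**

1 | cyclohexane-1,3-dione | O=C1CCCC(=O)C1 | starting material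
2 | prenyl bromide (1-bromo-3-methylbut-2-ene) | CC(C)=CCBr | starting material
3 | 2-(3-methylbut-2-enyl)cyclohexane-1,3-dione | CC(C)=CCC1C(=O)CCCC1=O | intermediate
4 | 2-(3-methylbut-2-enyl)-3-(triisopropylsilyloxy)cyclohex-2-en-1-one | CC(C)=CCC1=C(O[Si](C(C)C)(C(C)C)C(C)C)CCCC1=O | intermediate
5 | lithium 6-(3-methylbut-2-enyl)-5-(triisopropylsilyloxy)cyclohexa-1,5-dien-1-olate | [Li]OC1=CCCC(O[Si](C(C)C)(C(C)C)C(C)C)=C1CC=C(C)C | intermediate
6 | 2,6-bis(3-methylbut-2-enyl)-3-(triisopropylsilyloxy)cyclohex-2-en-1-one (racemic) | CC(C)=CCC1CCC(O[Si](C(C)C)(C(C)C)C(C)C)=C(CC=C(C)C)C1=O | intermediate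
7 | lithium 2,6-bis(3-methylbut-2-enyl)-5-(triisopropylsilyloxy)cyclohexa-1,5-dien-1-olate | [Li]OC1=C(CC=C(C)C)CCC(O[Si](C(C)C)(C(C)C)C(C)C)=C1CC=C(C)C | intermediate
8 | 2,4-bis(3-methylbut-2-enyl)-1-(triisopropylsilyloxy)-3-(trimethylsilyloxy)cyclohexa-1,3-diene | CC(C)=CCC1=C(O[Si](C)(C)C)C(CC=C(C)C)=C(O[Si](C(C)C)(C(C)C)C(C)C)CC1 | intermediate
9 | methyl 4-hydroxybenzoate | COC(=O)c1ccc(O)cc1 | starting material
10 | methyl 4-(triisopropylsilyloxy)benzoate | COC(=O)c1ccc(O[Si](C(C)C)(C(C)C)C(C)C)cc1 | intermediate
11 | N-methoxy-N-methyl-4-(triisopropylsilyloxy)benzamide | CON(C)C(=O)c1ccc(O[Si](C(C)C)(C(C)C)C(C)C)cc1 | intermediate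
12 | chloroacetaldehyde dimethyl acetal | COC(CCl)OC | starting material
13 | lithium methoxyacetylide | [Li]C#COC | intermediate
14 | 3-methoxy-1-[4-(triisopropylsilyloxy)phenyl]prop-2-yn-1-one | COC#CC(=O)c1ccc(O[Si](C(C)C)(C(C)C)C(C)C)cc1 | intermediate
15 | [3-methoxy-4,6-bis(3-methylbut-2-enyl)-1-(triisopropylsilyloxy)-5-(trimethylsilyloxy)bicyclo[2.2.2]octa-2,5-dien-2-yl][4-(triisopropylsilyloxy)phenyl]methanone (racemic; the two bridgeheads are geometrically coupled) | COC1=C(C(=O)c2ccc(O[Si](C(C)C)(C(C)C)C(C)C)cc2)C2(O[Si](C(C)C)(C(C)C)C(C)C)CCC1(CC=C(C)C)C(O[Si](C)(C)C)=C2CC=C(C)C | intermediate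
16 | [2-methoxy-3,5-bis(3-methylbut-2-enyl)-6-(triisopropylsilyloxy)-4-(trimethylsilyloxy)phenyl][4-(triisopropylsilyloxy)phenyl]methanone | COc1c(CC=C(C)C)c(O[Si](C)(C)C)c(CC=C(C)C)c(O[Si](C(C)C)(C(C)C)C(C)C)c1C(=O)c1ccc(O[Si](C(C)C)(C(C)C)C(C)C)cc1 | intermediate
17 | [4-hydroxy-2-methoxy-3,5-bis(3-methylbut-2-enyl)-6-(triisopropylsilyloxy)phenyl][4-(triisopropylsilyloxy)phenyl]methanone | COc1c(CC=C(C)C)c(O)c(CC=C(C)C)c(O[Si](C(C)C)(C(C)C)C(C)C)c1C(=O)c1ccc(O[Si](C(C)C)(C(C)C)C(C)C)cc1 | intermediate
18 | [2,4-dimethoxy-3,5-bis(3-methylbut-2-enyl)-6-(triisopropylsilyloxy)phenyl][4-(triisopropylsilyloxy)phenyl]methanone | COc1c(CC=C(C)C)c(OC)c(CC=C(C)C)c(O[Si](C(C)C)(C(C)C)C(C)C)c1C(=O)c1ccc(O[Si](C(C)C)(C(C)C)C(C)C)cc1 | intermediate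
19 | [2-hydroxy-4-methoxy-3,5-bis(3-methylbut-2-enyl)-6-(triisopropylsilyloxy)phenyl][4-(triisopropylsilyloxy)phenyl]methanone | COc1c(CC=C(C)C)c(O)c(C(=O)c2ccc(O[Si](C(C)C)(C(C)C)C(C)C)cc2)c(O[Si](C(C)C)(C(C)C)C(C)C)c1CC=C(C)C | intermediate
20 | vismiaphenone D | COc1c(CC=C(C)C)c(O)c(C(=O)c2ccc(O)cc2)c(O)c1CC=C(C)C | target

**Total step count:** 12. **Longest linear sequence:** 9 (steps 1–4 and 8–12).

**Steps most likely to fail**

**Step 8.** The donor oxygen raises the acceptor orbital of the alkyne and both diene termini are fully substituted. The addition may therefore be outpaced by thermal oligomerisation of the ynone, by protodesilylation of the enol ether, or by hydrogen shifts that move the diene out of register.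

The fallback uses known chemistry and takes ring A from an arene instead of building it. It sets out from 11 and 2 and comes back to the route at 18.
- Commercial 1,3,5-trimethoxybenzene is lithiated between two methoxy groups (nBuLi, THF, 0 °C) and alkylated with 2 to give 1,3,5-trimethoxy-2-(3-methylbut-2-enyl)benzene F1.
- A second directed lithiation and alkylation with 2 gives 1,3,5-trimethoxy-2,4-bis(3-methylbut-2-enyl)benzene F2.
- Lithiation of the last ring position and acylation with 11 gives [2,4,6-trimethoxy-3,5-bis(3-methylbut-2-enyl)phenyl][4-(triisopropylsilyloxy)phenyl]methanone F3.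
- MgI2·OEt2 removes one of the two equivalent ortho methyl groups and stops at the chelated phenol [2-hydroxy-4,6-dimethoxy-3,5-bis(3-methylbut-2-enyl)phenyl][4-(triisopropylsilyloxy)phenyl]methanone F4.
- iPr3SiOTf and 2,6-lutidine convert F4 into 18, after which steps 11 and 12 follow unchanged.

**Step 7.** The liberated amines may add in conjugate fashion to the ynone during the quench. The ynol ether may be hydrated on work-up or on silica, or the acylation may stall.

The fallback replaces acylation by addition and oxidation. It sets out from 11 and comes back at 14.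
- iBu2AlH (THF, −78 °C) reduces 11 to 4-(triisopropylsilyloxy)benzaldehyde F5.
- Acetylide 13, generated as in step 7, adds to F5 to give racemic 3-methoxy-1-[4-(triisopropylsilyloxy)phenyl]prop-2-yn-1-ol F6, which is not a Michael acceptor and is freed from the amines by extraction.
- MnO2 (CH2Cl2, rt, neutral) oxidises the benzylic propargylic alcohol F6 to 14.

**Step 3.** Silyl transfer from the vinylogous silyl ester to the dienolate oxygen, proton exchange leading to double alkylation, or hydrolysis during isolation may erode the alkylation.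

The fallback carries the alkylation out on the robust methyl vinylogous ester. It sets out from 3 and comes back at 6.
- Me2SO4 and K2CO3 in acetone give 3-methoxy-2-(3-methylbut-2-enyl)cyclohex-2-en-1-one F7.
- LiN(iPr)2 and then 2 give racemic 3-methoxy-2,6-bis(3-methylbut-2-enyl)cyclohex-2-en-1-one F8.
- Aqueous NaOH in THF at reflux hydrolyses the enol ether to 2,4-bis(3-methylbut-2-enyl)cyclohexane-1,3-dione F9.
- iPr3SiOTf and Et3N silylate the less hindered oxygen, the one next to the ring CH2, which gives 6.

**Further compounds**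

F1 | step 8 | 1,3,5-trimethoxy-2-(3-methylbut-2-enyl)benzene | COc1cc(OC)c(CC=C(C)C)c(OC)c1
F2 | step 8 | 1,3,5-trimethoxy-2,4-bis(3-methylbut-2-enyl)benzene | COc1cc(OC)c(CC=C(C)C)c(OC)c1CC=C(C)C
F3 | step 8 | [2,4,6-trimethoxy-3,5-bis(3-methylbut-2-enyl)phenyl][4-(triisopropylsilyloxy)phenyl]methanone | COc1c(CC=C(C)C)c(OC)c(CC=C(C)C)c(OC)c1C(=O)c1ccc(O[Si](C(C)C)(C(C)C)C(C)C)cc1
F4 | step 8 | [2-hydroxy-4,6-dimethoxy-3,5-bis(3-methylbut-2-enyl)phenyl][4-(triisopropylsilyloxy)phenyl]methanone | COc1c(CC=C(C)C)c(OC)c(CC=C(C)C)c(O)c1C(=O)c1ccc(O[Si](C(C)C)(C(C)C)C(C)C)cc1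
F5 | step 7 | 4-(triisopropylsilyloxy)benzaldehyde | O=Cc1ccc(O[Si](C(C)C)(C(C)C)C(C)C)cc1
F6 | step 7 | 3-methoxy-1-[4-(triisopropylsilyloxy)phenyl]prop-2-yn-1-ol (racemic) | COC#CC(O)c1ccc(O[Si](C(C)C)(C(C)C)C(C)C)cc1
F7 | step 3 | 3-methoxy-2-(3-methylbut-2-enyl)cyclohex-2-en-1-one | COC1=C(CC=C(C)C)C(=O)CCC1
F8 | step 3 | 3-methoxy-2,6-bis(3-methylbut-2-enyl)cyclohex-2-en-1-one (racemic) | COC1=C(CC=C(C)C)C(=O)C(CC=C(C)C)CC1
F9 | step 3 | 2,4-bis(3-methylbut-2-enyl)cyclohexane-1,3-dione | CC(C)=CCC1CCC(=O)C(CC=C(C)C)C1=O
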